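the same everywhere: starting material 1.5 M; free catalyst 15 mol%
- alpha: second substrate 1 equiv; reagent 0.80 equiv; temperature 35 °C; the very flask that is asked about, followed so far
- beta: second substrate 1 equiv; reagent 0.80 equiv; temperature 20 °C; run made earlier
- flask: second substrate 1.00 equiv; reagent 0.800 equiv; temperature 35 °C; time 8.0 d

- alpha (time / h: target / %): 12.0: 25.7; 25.0: 36.4; 40.0: 38.6; 72.0: 39.8; 144: 37.4
- beta (time / h: target / %): 25.0: 11.2; 48.0: 17.3; 96.0: 27.8; 144: 31.6; 288: 30.5

(each reading ± 1 percentage point)

- ash: at 8.0 d add free catalyst, 100% of the amount charged, then wait 8.0 d
- oak: change nothing and wait 8.0 d more
- cedar: at 8.0 d raise the temperature by 25 K, then wait 8.0 d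
- birch: at 8.0 d take out 90% of the target then present, then wait 8.0 d
- alder: at 8.0 d add reagent, 50.0% of the amount charged, then wait 8.0 d

- what is taken out of target is counted as made
- additions bring no volume worth counting

1. target, in percent of the starting material first charged, at 8.0 d
2. the option that brings most further target ("none" if no option brings more than 2 percentage points) (ash / oak / cedar / birch / alder / none)
3. target present, with what was taken out counted in, in percent of the starting material first charged, after oak
4. target present, with what was taken out counted in, in percent of the starting material first charged, after birch

- A small charge is where you start: the flask holds 0.800 equiv of reagent per starting material, with second substrate and free catalyst beside them, so if one reagent makes one target, you should suspect reagent as the limiting reagent and ask what the end state must be before asking how fast it comes.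
- The alpha run has the flask's own recipe and levels off, its last three readings averaging 38.6%, which gives you the reagent yield 0.482, the target made per reagent charged, both counted per starting material.
- Your objection is that a yield of 0.482 does not say where the rest of the reagent went: a second consumer of reagent, with the second substrate as the obvious suspect, could draw this plateau, but so could a dying catalyst or an equilibrium, so what follows is a wager on consumed reagent.
- The cold beta run at least fits a competition for reagent, since its last two readings give a yield of 0.388, lower than the warm one, as when two routes share reagent in a ratio that shifts with temperature.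
- For the speed, if you take the rise as exponential, the first alpha reading gives a rate constant of 0.0913 h⁻¹ towards the plateau, a half-time of 7.59 h, so 8.0 d is about 25.3 half-times and you put the flask at 38.6%.
- You might object that target fades, but the alpha drop of 2.4 percentage points lies between two readings that each scatter by 1 point, so you carry no fade, and you reckon oak and birch, with what is taken out counted in, at 38.6%.
- On your wager, ash and cedar bring no new reagent into the flask, while alder adds 50.0% of the charge, which you reckon at 19 points of further target, so alder is your choice.
- The forecast said 36.2%, ash, 31.5% after oak and 37% after birch, on the ground that "I favour lost catalyst, with fresh catalyst restarting reaction".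
- The flask gives 38.9%, with 38.9% after oak, 38.9% after birch, and alder as the best option.

    starting material + free catalyst ⇌ catalyst intermediate A (K = 2.10 M⁻¹, k = 0.350 M⁻¹ h⁻¹, Ea = 67.0 kJ mol⁻¹, ΔH = −11.0 kJ mol⁻¹)
    reagent + catalyst intermediate A → free catalyst + target (k = 1.90 M⁻¹ h⁻¹, Ea = 54.0 kJ mol⁻¹)
    second substrate + free catalyst ⇌ catalyst intermediate B (K = 1.20 M⁻¹, k = 7.80 M⁻¹ h⁻¹, Ea = 60.0 kJ mol⁻¹, ΔH = −45.0 kJ mol⁻¹)
    reagent + catalyst intermediate B → free catalyst + second product (k = 0.460 M⁻¹ h⁻¹, Ea = 70.0 kJ mol⁻¹)
    reagent + target → over-reaction product (k = 0.0150 M⁻¹ h⁻¹, Ea = 72.0 kJ mol⁻¹)
    (constants at 35 °C)

- At 192 h the flask holds 0% of its reagent and 52.1% of its starting material, and alder adds 21 points of target where the reagent yield reckoned 19 points. Carried to the neighbouring flask with 0.480 equiv of reagent, the same yield reckons 23.1%, and that flask stands at 27.1%.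

The runs are simulated with made-up constants; scatter was added.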